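Locants used throughout: phthalide C1 (C=O), O2, C3, C3a–C7a; spiroketal ring A = O1, C2 (bears the chain), C3, C4, C5 (spiro); ring B = C5, O6, C7 (bears the methyl), C8, C9.

## The problem

The target is a (3R)-5,7-dimethoxyphthalide joined through an unbranched hexamethylene chain to C2 of a (2R,5S,7R)-7-methyl-1,6-dioxaspiro[4.4]nonane. The chain has no functional group, so each C–C bond in it should come from plain alkyl building blocks and not from functionality that must be removed later. C3 of the phthalide is seven bonds from C2, so no relay of stereochemistry is possible and C3 needs reagent control. C2 and C7 are isolated carbinol carbons of the kind enantiopure epoxides supply.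

The hard centre is the spiro carbon C5. In a [4.4] spiroketal both rings are flexible envelopes, and the anomeric preference that fixes a [5.5] system is weak. Acid equilibration is therefore expected to return both C5 epimers (alkyl groups anti or syn to the oxygen of the other ring) in comparable amounts, and C2 and C7 bias C5 only weakly. C5 must be set under kinetic control and must not meet acid afterwards. The phthalide, an electrophilic lactone with an acidic benzylic C3–H, does not tolerate acetylides, Grignard reagents or strong base, so the order of events matters.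

The feature that opens a way is that C5 is a ketal carbon flanked in ring A by the methylene C4, while O6 hangs on the three-carbon arm C9–C8–C7. Ring A can therefore be written as a 2,3-dihydrofuran (enol ether C4=C5): protonation at C4 unmasks an oxocarbenium ion at C5 that O6 captures in a five-membered closure. That enol ether is in turn an isomer of an alkyne C4≡C5 with the C2 hydroxyl in the homopropargylic position.

## Retrosynthesis

**Target 25 to spiroketal bromo carbamate 22.** The aryl–carbonyl bond C7a–C1 of the lactone is cut. Forward, bromine–lithium exchange on 22 gives an aryllithium that takes the carbonyl from the neighbouring N,N-diethylcarbamate. This places ring closure of the phthalide last and under basic conditions at low temperature, so the spiroketal sees no acid after C5 is set and the lactone never meets a carbon nucleophile. The carbamate serves first as protecting group and then as the C1 donor; the C3–O bond is never broken.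

**22 to hydroxy enol ether 20 (key disconnection).** The C5–O6 bond is cut. 20 lacks the spiro centre and ring B, and its three stereocentres are all simple carbinol carbons. Against dehydrative closure of a keto diol, this cut offers a kinetic pathway: addition of an alcohol across an enol ether is irreversible under weak-acid, aprotic, cold conditions, and the face of addition can be dictated by a confined chiral Brønsted acid. The forward step must add O6 to the face of ring A anti to the C2 side chain and must not let 22 re-ionise.

**20 to alkynol 18 via silyl ether 19.** The O1–C5 bond is cut; C4=C5 becomes C10≡C11 of an open chain. Only the C8 hydroxyl of 18 is free, and it reaches C11 in a 5-endo-dig closure. The silyl ether on C14 stops the sequence at the enol ether. Without it a metal catalyst would close both rings and the second closure would escape control.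

**18 to epoxide 11 and alkyne 16.** The propargylic bond C9–C10 is cut. Opening a terminal epoxide with an acetylide joins the two halves and delivers the C8 carbinol with the epoxide's configuration. Placing the alkyne one bond further (C11≡C12) would need an sp–sp3 alkylation with a less accessible 1,3-difunctional electrophile.

**16 to (R)-propylene oxide 13 and propargyl bromide 12 via alcohol 15.** The C3–C4 bond of the hexynol is cut; the C14 stereocentre of 18 is bought as 13.

**11 back to 8-bromooct-1-ene 1 and 3,5-dimethoxybenzonitrile 2.** The epoxide comes from the terminal alkene of 9 by epoxidation to 10 and hydrolytic kinetic resolution. The ring bromine comes from electrophilic bromination of carbamate 8. The C1 stereocentre comes from asymmetric transfer hydrogenation of aryl ketone 5 to alcohol 6, and 5 from addition of the Grignard reagent of 1 to 2. The whole chain between the two ring systems is thus one commercial C8 unit.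

## Roads not taken

**Alternative 1:** The most obvious cut is a C–C bond in the middle of the chain, made by olefination and hydrogenation. Phthalide aldehyde A1 and tetrazolyl sulfone A2 would be joined by Julia–Kocienski olefination and the alkene hydrogenated. A2 carries a spiroketal closed by acid-mediated dehydration, so it is formed as both C5 epimers. The epimers travel together to the end, and the target would emerge mixed with its C5 epimer A3, differing only at a centre remote from every polar group. The chosen plan leaves C5 open until a catalyst-controlled step and does not create an alkene only to erase it.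

**Alternative 2:** Cut C3–C4 and C8–C9 on either side of the spiro carbon. Acetone N,N-dimethylhydrazone A4 would be alkylated in turn with epoxides 13 and 11 (azaenolate openings), the hydrazone hydrolysed to keto diol A5, and both rings closed by acid. This is the shortest way to the carbon skeleton and joins the fragments at the future spiro carbon. But a keto diol can only close by reversible, water-releasing ketalisation, so 22 would arise as one component of the equilibrium mixture of C5 epimers. The alkyne of 18 stores the same oxidation level and can be released as an enol ether, which enters a kinetic manifold.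

**Alternative 3:** Cut the same C5–O6 bond but trigger it with an epoxide. Epoxidation of the enol ether of 20 followed by Ti(OiPr)4-mediated epoxide-opening spirocyclisation (retention at C5) would give the 4-hydroxy spiroketal A6, and Barton–McCombie deoxygenation would lead to 22. This is kinetic and substrate-controlled, but C5 is then relayed from the face of epoxidation, which is governed only by the C2 side chain across ring A. The selectivity problem is moved, not solved, and three steps are spent on a hydroxyl the target does not have. The chosen plan lets a catalyst choose the face directly.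

Key step: step 12

Assumption: the sense of induction of the confined acid in step 12 cannot be derived from first principles for this substrate, so the (S,S) catalyst is written provisionally and its antipode is used if that proves to be the matched one. Metal alkoxides that are merely protonated on work-up are not numbered.

## Route

Step 1
Reactants: 1 8-bromooct-1-ene; 2 3,5-dimethoxybenzonitrile
Product: 5 1-(3,5-dimethoxyphenyl)non-8-en-1-one, via oct-7-en-1-ylmagnesium bromide 3 (not isolated), via N-bromomagnesio ketimine 4 (not isolated)
Conditions: 1, Mg, I2 (cat.), THF, 40 °C; then 2, THF, reflux; then 2 M aq. HCl, rt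
Reagents that add atoms: water, O
Why: Grignard addition to an aryl nitrile stops at the ketimine salt, which cannot add a second equivalent; acidic hydrolysis gives the ketone and brings in the whole C8 chain with its terminal alkene.

Step 2
Reactants: 5 1-(3,5-dimethoxyphenyl)non-8-en-1-one
Product: 6 (1R)-1-(3,5-dimethoxyphenyl)non-8-en-1-ol
Conditions: RuCl[(R,R)-TsDPEN](p-cymene) (1 mol%), HCO2H/Et3N (5:2), CH2Cl2, 30 °C
Reagents that add atoms: none
Why: Noyori asymmetric transfer hydrogenation of an aryl n-alkyl ketone; the (R,R) catalyst is the one expected to deliver hydride to the Si face and give the (R) carbinol, and the isolated alkene is not reduced.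

Step 3
Reactants: 6 (1R)-1-(3,5-dimethoxyphenyl)non-8-en-1-ol
Product: 8 (1R)-1-(3,5-dimethoxyphenyl)non-8-en-1-yl N,N-diethylcarbamate, via sodium alkoxide 7 (not isolated)
Conditions: NaH, THF, 0 °C; then Et2NCOCl, reflux
Reagents that add atoms: N,N-diethylcarbamoyl chloride, CCN(CC)C(=O)Cl
Why: O-acylation of the sodium alkoxide; the carbamate protects the benzylic carbinol through the organometallic steps and later supplies the lactone carbonyl.

Step 4
Reactants: 8 (1R)-1-(3,5-dimethoxyphenyl)non-8-en-1-yl N,N-diethylcarbamate
Product: 9 (1R)-1-(2-bromo-3,5-dimethoxyphenyl)non-8-en-1-yl N,N-diethylcarbamate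
Conditions: NBS (1.0 equiv), MeCN, 0 °C, dark
Reagents that add atoms: N-bromosuccinimide, O=C1CCC(=O)N1Br
Why: Electrophilic aromatic bromination goes para to one methoxy group and ortho to the other; the two such positions are equivalent and the position between the methoxy groups is more hindered, while the alkene is left alone in the absence of radical initiation.

Step 5
Reactants: 9 (1R)-1-(2-bromo-3,5-dimethoxyphenyl)non-8-en-1-yl N,N-diethylcarbamate
Product: 10 (1R)-1-(2-bromo-3,5-dimethoxyphenyl)-7-(oxiran-2-yl)heptyl N,N-diethylcarbamate (both epimers at the oxirane carbon)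
Conditions: mCPBA, NaHCO3, CH2Cl2, 0 °C to rt
Reagents that add atoms: 3-chloroperoxybenzoic acid, OOC(=O)c1cccc(Cl)c1
Why: Prilezhaev epoxidation of the terminal alkene; the remote C1 centre gives no facial control, so both epimers form and are resolved in the next step.

Step 6
Reactants: 10 (1R)-1-(2-bromo-3,5-dimethoxyphenyl)-7-(oxiran-2-yl)heptyl N,N-diethylcarbamate (epimer mixture)
Product: 11 (1R)-1-(2-bromo-3,5-dimethoxyphenyl)-7-[(2R)-oxiran-2-yl]heptyl N,N-diethylcarbamate
Conditions: (R,R)-(salen)Co(OAc) (trivalent cobalt, 1 mol%), H2O (0.55 equiv), THF, 0 °C to rt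
Reagents that add atoms: none
Why: Jacobsen hydrolytic kinetic resolution; the catalyst enantiomer that hydrolyses the (S)-epoxide is used, so the (R)-epoxide remains and the other epimer is removed as its diol, at the cost of half the material.

Step 7
Reactants: 12 3-bromoprop-1-yne (propargyl bromide); 13 (2R)-2-methyloxirane ((R)-propylene oxide)
Product: 15 (2R)-hex-5-yn-2-ol, via allenylmagnesium bromide 14 (not isolated)
Conditions: 12, Mg, HgCl2 (cat.), Et2O, 0 °C; then 13, −20 °C to rt; aq. NH4Cl
Reagents that add atoms: none
Why: The allenyl Grignard reagent attacks with propargylic transposition (SE2′) at the unsubstituted carbon of the epoxide, so the terminal alkyne results and the stereocentre of 13 is untouched.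

Step 8
Reactants: 15 (2R)-hex-5-yn-2-ol
Product: 16 tert-butyl{[(2R)-hex-5-yn-2-yl]oxy}dimethylsilane
Conditions: TBSCl, imidazole, DMF, rt
Reagents that add atoms: tert-butyldimethylsilyl chloride, CC(C)(C)[Si](C)(C)Cl
Why: Standard silylation; the silyl ether later keeps this oxygen from closing its ring until the catalyst-controlled step.

Step 9
Reactants: 16 tert-butyl{[(2R)-hex-5-yn-2-yl]oxy}dimethylsilane; 11 (1R)-1-(2-bromo-3,5-dimethoxyphenyl)-7-[(2R)-oxiran-2-yl]heptyl N,N-diethylcarbamate
Product: 18 (1R,8R,14R)-1-(2-bromo-3,5-dimethoxyphenyl)-14-[(tert-butyldimethylsilyl)oxy]-8-hydroxypentadec-10-yn-1-yl N,N-diethylcarbamate, via lithium acetylide 17 (not isolated)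
Conditions: 16 (1.3 equiv), n-BuLi, THF, −78 °C; BF3·OEt2; then 11, −78 °C; aq. NaHCO3
Reagents that add atoms: none
Why: BF3-promoted SN2 opening of a terminal epoxide by a lithium acetylide at the unsubstituted carbon, so C8 keeps the (R) configuration of 11; the acetylide neither exchanges with the aryl bromide nor attacks the diethylcarbamate at −78 °C.

Step 10
Reactants: 18 (1R,8R,14R)-1-(2-bromo-3,5-dimethoxyphenyl)-14-[(tert-butyldimethylsilyl)oxy]-8-hydroxypentadec-10-yn-1-yl N,N-diethylcarbamate
Product: 19 (1R)-1-(2-bromo-3,5-dimethoxyphenyl)-7-[(2R)-5-{(3R)-3-[(tert-butyldimethylsilyl)oxy]butyl}-2,3-dihydrofuran-2-yl]heptyl N,N-diethylcarbamate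
Conditions: PdCl2(PhCN)2 (5 mol%), 4 Å MS, THF, rt
Reagents that add atoms: none
Why: Divalent palladium activates the alkyne for 5-endo-dig attack of the only free hydroxyl (C8–OH onto C11) and protodemetalation releases the 2,3-dihydrofuran, a known cycloisomerisation of 3-alkyn-1-ols; the silyl ether cannot take part, and sieves suppress hydration.

Step 11
Reactants: 19 (1R)-1-(2-bromo-3,5-dimethoxyphenyl)-7-[(2R)-5-{(3R)-3-[(tert-butyldimethylsilyl)oxy]butyl}-2,3-dihydrofuran-2-yl]heptyl N,N-diethylcarbamate
Product: 20 (1R)-1-(2-bromo-3,5-dimethoxyphenyl)-7-{(2R)-5-[(3R)-3-hydroxybutyl]-2,3-dihydrofuran-2-yl}heptyl N,N-diethylcarbamate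
Conditions: Bu4NF, THF, 0 °C to rt; work-up and filtration through basic alumina with Et3N-doped solvents
Reagents that add atoms: none
Why: Fluoride desilylation is basic and leaves the enol ether unprotonated; all contact with acidic surfaces is avoided so that 20 reaches the next step uncyclised.

Step 12
Reactants: 20 (1R)-1-(2-bromo-3,5-dimethoxyphenyl)-7-{(2R)-5-[(3R)-3-hydroxybutyl]-2,3-dihydrofuran-2-yl}heptyl N,N-diethylcarbamate
Product: 22 (1R)-1-(2-bromo-3,5-dimethoxyphenyl)-7-[(2R,5S,7R)-7-methyl-1,6-dioxaspiro[4.4]nonan-2-yl]heptyl N,N-diethylcarbamate, via oxocarbenium ion pair 21 (not isolated)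
Conditions: (S,S)-imidodiphosphoric acid built from two 3,3′-bis(2,4,6-triethylphenyl)-BINOL units (5 mol%), 4 Å MS, MTBE, −35 °C; then Et3N
Reagents that add atoms: none
Why: The confined acid protonates the enol ether of 20 at C4 and gives the oxocarbenium ion 21 (C5=O1) as a contact ion pair inside the chiral pocket; the C7 hydroxyl, hydrogen-bonded to a phosphoryl oxygen of the anion, adds to C5 and returns the proton to the catalyst. The closest known reaction type is the chiral Brønsted acid-catalysed spiroacetalisation of hydroxy enol ethers, which is documented for small unfunctionalised spiroketals, the 1,6-dioxaspiro[4.4]nonane skeleton among them, and for catalyst-controlled access to either spiro epimer. Ring B closes in a 5-exo-trig mode (O6 onto C5, with C5=O1 exocyclic to the new ring); ring A is already in place. The only new stereocentre is C5 and it is controlled by the catalyst, since proton and oxygen are delivered on the same face of the dihydrofuran and the face occupied by the catalyst decides the configuration. The step needs addition on the face of ring A anti to the C2 side chain, which gives the (5S) isomer with both alkyl groups anti to the oxygen of the other ring; the C2 substituent shields the syn face across O1, so substrate bias and one catalyst enantiomer should reinforce each other. It also needs kinetic control, which the weak acid, the ether solvent, the low temperature and the exclusion of water should secure, and the amine quench removes the acid before warming. Chemoselectivity follows from the C7 hydroxyl being the only protic nucleophile, with carbamate and aryl bromide inert.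

Step 13
Reactants: 22 (1R)-1-(2-bromo-3,5-dimethoxyphenyl)-7-[(2R,5S,7R)-7-methyl-1,6-dioxaspiro[4.4]nonan-2-yl]heptyl N,N-diethylcarbamate
Product: 25 (3R)-5,7-dimethoxy-3-{6-[(2R,5S,7R)-7-methyl-1,6-dioxaspiro[4.4]nonan-2-yl]hexyl}-2-benzofuran-1(3H)-one (target), via aryllithium 23 (not isolated), via tetrahedral lithium alkoxide 24 (not isolated)
Conditions: t-BuLi (2.2 equiv), THF, −78 °C; then pH 7 phosphate buffer
Reagents that add atoms: none
Why: Bromine–lithium exchange is faster than any deprotonation, and the aryllithium attacks the neighbouring carbamate carbonyl in a 5-exo-trig closure (Parham-type cyclisation); the adduct should persist at −78 °C and collapse to the lactone on quench, the C3–O bond is never broken so C3 stays (R), and the spiroketal is inert to base.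

## Compound list

1 | 8-bromooct-1-ene | C=CCCCCCCBr | starting material
2 | 3,5-dimethoxybenzonitrile | COc1cc(OC)cc(C#N)c1 | starting material
3 | oct-7-en-1-ylmagnesium bromide | C=CCCCCCC[Mg]Br | intermediate
4 | N-bromomagnesio ketimine of 1-(3,5-dimethoxyphenyl)non-8-en-1-one | COc1cc(OC)cc(C(=N[Mg]Br)CCCCCCC=C)c1 | intermediate
5 | 1-(3,5-dimethoxyphenyl)non-8-en-1-one | COc1cc(OC)cc(C(=O)CCCCCCC=C)c1 | intermediate
6 | (1R)-1-(3,5-dimethoxyphenyl)non-8-en-1-ol | COc1cc(OC)cc([C@H](O)CCCCCCC=C)c1 | intermediate
7 | sodium (1R)-1-(3,5-dimethoxyphenyl)non-8-en-1-olate | COc1cc(OC)cc([C@H](O[Na])CCCCCCC=C)c1 | intermediate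
8 | (1R)-1-(3,5-dimethoxyphenyl)non-8-en-1-yl N,N-diethylcarbamate | COc1cc(OC)cc([C@H](OC(=O)N(CC)CC)CCCCCCC=C)c1 | intermediate
9 | (1R)-1-(2-bromo-3,5-dimethoxyphenyl)non-8-en-1-yl N,N-diethylcarbamate | COc1cc(OC)c(Br)c([C@H](OC(=O)N(CC)CC)CCCCCCC=C)c1 | intermediate
10 | (1R)-1-(2-bromo-3,5-dimethoxyphenyl)-7-(oxiran-2-yl)heptyl N,N-diethylcarbamate, both epimers at the oxirane carbon | COc1cc(OC)c(Br)c([C@H](OC(=O)N(CC)CC)CCCCCCC2CO2)c1 | intermediate
11 | (1R)-1-(2-bromo-3,5-dimethoxyphenyl)-7-[(2R)-oxiran-2-yl]heptyl N,N-diethylcarbamate | COc1cc(OC)c(Br)c([C@H](OC(=O)N(CC)CC)CCCCCC[C@@H]2CO2)c1 | intermediate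
12 | 3-bromoprop-1-yne (propargyl bromide) | C#CCBr | starting material
13 | (2R)-2-methyloxirane ((R)-propylene oxide) | C[C@@H]1CO1 | starting material
14 | propa-1,2-dien-1-ylmagnesium bromide (allenylmagnesium bromide) | C=C=C[Mg]Br | intermediate
15 | (2R)-hex-5-yn-2-ol | C[C@@H](O)CCC#C | intermediate
16 | tert-butyl{[(2R)-hex-5-yn-2-yl]oxy}dimethylsilane | C[C@@H](O[Si](C)(C)C(C)(C)C)CCC#C | intermediate
17 | lithium acetylide of 16, {(5R)-5-[(tert-butyldimethylsilyl)oxy]hex-1-yn-1-yl}lithium | C[C@@H](O[Si](C)(C)C(C)(C)C)CCC#C[Li] | intermediate
18 | (1R,8R,14R)-1-(2-bromo-3,5-dimethoxyphenyl)-14-[(tert-butyldimethylsilyl)oxy]-8-hydroxypentadec-10-yn-1-yl N,N-diethylcarbamate | COc1cc(OC)c(Br)c([C@H](OC(=O)N(CC)CC)CCCCCC[C@@H](O)CC#CCC[C@@H](C)O[Si](C)(C)C(C)(C)C)c1 | intermediate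
19 | (1R)-1-(2-bromo-3,5-dimethoxyphenyl)-7-[(2R)-5-{(3R)-3-[(tert-butyldimethylsilyl)oxy]butyl}-2,3-dihydrofuran-2-yl]heptyl N,N-diethylcarbamate | COc1cc(OC)c(Br)c([C@H](OC(=O)N(CC)CC)CCCCCC[C@@H]2CC=C(CC[C@@H](C)O[Si](C)(C)C(C)(C)C)O2)c1 | intermediate
20 | (1R)-1-(2-bromo-3,5-dimethoxyphenyl)-7-{(2R)-5-[(3R)-3-hydroxybutyl]-2,3-dihydrofuran-2-yl}heptyl N,N-diethylcarbamate | COc1cc(OC)c(Br)c([C@H](OC(=O)N(CC)CC)CCCCCC[C@@H]2CC=C(CC[C@@H](C)O)O2)c1 | intermediate
21 | oxocarbenium ion from C4-protonation of 20 (cation shown; counter-ion is the imidodiphosphate of the catalyst) | COc1cc(OC)c(Br)c([C@H](OC(=O)N(CC)CC)CCCCCC[C@@H]2CCC(CC[C@@H](C)O)=[O+]2)c1 | intermediate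
22 | (1R)-1-(2-bromo-3,5-dimethoxyphenyl)-7-[(2R,5S,7R)-7-methyl-1,6-dioxaspiro[4.4]nonan-2-yl]heptyl N,N-diethylcarbamate | COc1cc(OC)c(Br)c([C@H](OC(=O)N(CC)CC)CCCCCC[C@@H]2CC[C@]3(CC[C@@H](C)O3)O2)c1 | intermediate
23 | aryllithium from 22 (lithium in place of bromine) | COc1cc(OC)c([Li])c([C@H](OC(=O)N(CC)CC)CCCCCC[C@@H]2CC[C@]3(CC[C@@H](C)O3)O2)c1 | intermediate
24 | lithium alkoxide of the 1-(diethylamino)-1-hydroxy-1,3-dihydroisobenzofuran adduct (tetrahedral intermediate, C1 unassigned) | COc1cc(OC)c2c(c1)[C@@H](CCCCCC[C@@H]1CC[C@]3(CC[C@@H](C)O3)O1)OC2(O[Li])N(CC)CC | intermediate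
25 | (3R)-5,7-dimethoxy-3-{6-[(2R,5S,7R)-7-methyl-1,6-dioxaspiro[4.4]nonan-2-yl]hexyl}-2-benzofuran-1(3H)-one | COc1cc(OC)c2c(c1)[C@@H](CCCCCC[C@@H]1CC[C@]3(CC[C@@H](C)O3)O1)OC2=O | target

## Step count and risks

Total: 13 steps. Longest linear sequence: 11 steps (steps 1–6 and 9–13); steps 7 and 8 make alkyne 16.

Least certain steps, most uncertain first:

**Step 12 (key).** The likely failures are poor facial selectivity at C5, if the catalyst pocket and the secondary C7 carbinol or the C2 side chain are mismatched, and loss of kinetic control through re-ionisation of the spiroketal. Uncatalysed closure of 20 by adventitious acid before it meets the catalyst would erode selectivity in the same way. The fallback gives up kinetic control. Starting from 20, PPTS (cat.) in CH2Cl2 at rt should give the equilibrium mixture of 22 and its (5R) epimer, (1R)-1-(2-bromo-3,5-dimethoxyphenyl)-7-[(2R,5R,7R)-7-methyl-1,6-dioxaspiro[4.4]nonan-2-yl]heptyl N,N-diethylcarbamate F1. The epimers are separated by preparative HPLC and F1 is returned to the same acid to regenerate the mixture, so the material converges on 22, where the route is rejoined.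

**Step 10.** The enol ether may react on under the metal, by intermolecular ketalisation with unconsumed alcohol, hydration by traces of water, or migration of the double bond, so that clean isolation fails. The fallback makes the over-reaction deliberate. Starting from 18, gold-catalysed tandem cycloisomerisation–hydroalkoxylation in methanol (Ph3PAuCl/AgBF4, monovalent gold, MeOH, rt) should give the mixed methyl ketal, (1R)-1-(2-bromo-3,5-dimethoxyphenyl)-7-[(2R)-5-{(3R)-3-[(tert-butyldimethylsilyl)oxy]butyl}-5-methoxyoxolan-2-yl]heptyl N,N-diethylcarbamate F2. Elimination of its methoxy group with TMSOTf/i-Pr2NEt in CH2Cl2 at −20 °C returns to 19. The regiochemistry of this elimination (ring versus side chain) is the residual uncertainty.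

**Step 13.** Possible failures are protonation of the aryllithium before acyl transfer, competing deprotonation at the benzylic C–H next to the carbamate, and epimerisation at C3 if lithium diethylamide is released before the quench. The fallback closes the lactone with carbon monoxide instead. Starting from 22, hydrolysis of the carbamate (KOH, aqueous EtOH, reflux; the spiroketal is stable to base) should give the bromo alcohol, (1R)-1-(2-bromo-3,5-dimethoxyphenyl)-7-[(2R,5S,7R)-7-methyl-1,6-dioxaspiro[4.4]nonan-2-yl]heptan-1-ol F6. Palladium-catalysed carbonylative lactonisation (Pd(OAc)2, Xantphos, CO 1 atm, Et3N, toluene, 90 °C) then gives 25.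

**Step 9.** The Lewis acid may open or rearrange the epoxide, or be tied up by the carbamate carbonyl, leaving precious 11 partly unconverted. The fallback builds the alkyne in two C–C bond formations without Lewis acid. Starting from 11, lithium acetylide–ethylenediamine complex in DMSO at rt should give the terminal alkyne, (1R,8R)-1-(2-bromo-3,5-dimethoxyphenyl)-8-hydroxyundec-10-yn-1-yl N,N-diethylcarbamate F4. Its dianion (LDA, 2.2 equiv, THF/DMPU, −78 to 0 °C) is alkylated at carbon with tert-butyl{[(2R)-4-iodobutan-2-yl]oxy}dimethylsilane F5, available in two steps from commercial (R)-butane-1,3-diol, which returns to 18.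

## Further compounds

F1 | step 12 | (1R)-1-(2-bromo-3,5-dimethoxyphenyl)-7-[(2R,5R,7R)-7-methyl-1,6-dioxaspiro[4.4]nonan-2-yl]heptyl N,N-diethylcarbamate (C5 epimer of 22) | COc1cc(OC)c(Br)c([C@H](OC(=O)N(CC)CC)CCCCCC[C@@H]2CC[C@@]3(CC[C@@H](C)O3)O2)c1
F2 | step 10 | (1R)-1-(2-bromo-3,5-dimethoxyphenyl)-7-[(2R)-5-{(3R)-3-[(tert-butyldimethylsilyl)oxy]butyl}-5-methoxyoxolan-2-yl]heptyl N,N-diethylcarbamate (both epimers at the ketal carbon) | COc1cc(OC)c(Br)c([C@H](OC(=O)N(CC)CC)CCCCCC[C@@H]2CCC(CC[C@@H](C)O[Si](C)(C)C(C)(C)C)(OC)O2)c1
F4 | step 9 | (1R,8R)-1-(2-bromo-3,5-dimethoxyphenyl)-8-hydroxyundec-10-yn-1-yl N,N-diethylcarbamate | COc1cc(OC)c(Br)c([C@H](OC(=O)N(CC)CC)CCCCCC[C@@H](O)CC#C)c1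
F5 | step 9 | tert-butyl{[(2R)-4-iodobutan-2-yl]oxy}dimethylsilane | C[C@H](CCI)O[Si](C)(C)C(C)(C)C
F6 | step 13 | (1R)-1-(2-bromo-3,5-dimethoxyphenyl)-7-[(2R,5S,7R)-7-methyl-1,6-dioxaspiro[4.4]nonan-2-yl]heptan-1-ol | COc1cc(OC)c(Br)c([C@H](O)CCCCCC[C@@H]2CC[C@]3(CC[C@@H](C)O3)O2)c1
A1 | alternative 1 | 3-[(1R)-4,6-dimethoxy-3-oxo-1,3-dihydro-2-benzofuran-1-yl]propanal (phthalide aldehyde) | COc1cc(OC)c2c(c1)[C@@H](CCC=O)OC2=O
A2 | alternative 1 | 5-({3-[7-methyl-1,6-dioxaspiro[4.4]nonan-2-yl]propyl}sulfonyl)-1-phenyl-1H-tetrazole, ring carbons C2 and C7 arranged as in the target, both C5 epimers | O=S(=O)(CCC[C@@H]1CCC2(CC[C@@H](C)O2)O1)c1nnnn1-c1ccccc1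
A3 | alternative 1 | (3R)-5,7-dimethoxy-3-{6-[(2R,5R,7R)-7-methyl-1,6-dioxaspiro[4.4]nonan-2-yl]hexyl}-2-benzofuran-1(3H)-one (C5 epimer of the target) | COc1cc(OC)c2c(c1)[C@@H](CCCCCC[C@@H]1CC[C@@]3(CC[C@@H](C)O3)O1)OC2=O
A4 | alternative 2 | acetone N,N-dimethylhydrazone | CC(C)=NN(C)C
A5 | alternative 2 | (1R,8R,14R)-1-(2-bromo-3,5-dimethoxyphenyl)-8,14-dihydroxy-11-oxopentadecyl N,N-diethylcarbamate (keto diol) | COc1cc(OC)c(Br)c([C@H](OC(=O)N(CC)CC)CCCCCC[C@@H](O)CCC(=O)CC[C@@H](C)O)c1
A6 | alternative 3 | 4-hydroxy derivative of 22, hydroxyl on C4 cis to O6 and trans to the C2 side chain | COc1cc(OC)c(Br)c([C@H](OC(=O)N(CC)CC)CCCCCC[C@@H]2C[C@@H](O)[C@]3(CC[C@@H](C)O3)O2)c1
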